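The data are calculated for an exercise, noise included.

The constants are hidden, so you begin from Tuesday's readings, with these flasks and questions in front of you.

| setting | Tuesday's | birch | cedar | elm | alder | larch |
|---|---|---|---|---|---|---|
| starting complex | 0.40 mM | 0.40 mM | 1.2 mM | 4.0 mM | 12 mM | 30 mM |
| gas | 7.9 mM (held) | 7.9 mM (held) | 7.9 mM (held) | 7.9 mM (held) | 7.9 mM (held) | 7.9 mM (held) |
| capture agent | 15 mM | 10.2 mM | 10.2 mM | 10.2 mM | 10.2 mM | 10.2 mM |
| remark | run made earlier |  |  |  |  |  |
| time |  | 3.0 h | 3.0 h | 3.0 h | 3.0 h | 3.0 h |

- Tuesday's (time / min: complex with four exchanged / %, starting complex / %): 20.0: 0, 48; 40.0: 0, 12; 60.0: 12, 2; 80.0: 24, 0; 120: 51, 0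

(scatter of a reading: 2 percentage points)

- at the start none of the gas is in solution
- "hardly changes" means that all values lie within two and a half points (for a concentration: within two and a half percent of the largest)
- no earlier run changes the charge of capture agent; that part of a forecast is a guess

* [complex with four exchanged] at the end for birch, cedar, elm, alder, larch, in this order
* the shape of the row from first to last (hardly changes / falls, then rises / rises all the way / falls all the way / rises, then falls)

With gas held at saturation, the logarithm of starting complex should fall on a straight line. But at the start none of the gas is in solution, so the line starts late, and that delay is a reading of τ, the time constant with which gas enters solution. Between 20.0 min and 40.0 min the logarithm falls at 0.0693 /min, and this line, run back to the full charge, starts at 9.41 min.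

I assume that gas enters in proportion to what is missing from saturation, so that it enters fastest at c_sat/τ, with c_sat its saturation concentration. I also assume that each complex takes up 4 molecules of gas, and call that number n. The delivery charge C is then the charge of starting complex that gas entering at this fastest rate serves in a time t, so C = c_sat t/(nτ). For 3.0 h this first τ gives 37.8 mM, and larch, at 30 mM, lies below it.

The weak link is τ: that stretch of the curve is still bending. From 40.0 min to 60.0 min the slope is 0.0896 /min, steeper, and the delay 16.3 min, although the last reading, 2%, is good only to 2 percentage points. The delivery charge C for 3.0 h is now 21.8 mM. Alder, at 12 mM, lies below it, but larch, at 30 mM, lies above it. So my row rises up to alder and falls at larch.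

The forecast gives 0.34 mM, 1 mM, 1.2 mM, 0.2 mM and 0.05 mM, a row that rises, then falls. Its turn comes earlier than mine and rests on capture agent: “Elm exceeds the capacity, so released ligand builds up and competes”.

The flasks give 0.304 mM, 0.889 mM, 2.69 mM, 5.39 mM and 2.93 mM, a row that rises, then falls and turns at 14 mM, with alder at its peak against the forecast's 0.2 mM.

    complex with one exchanged + incoming ligand → leaving ligand + complex with two exchanged (k = 13.0 /M/min)
    complex with three exchanged + incoming ligand → leaving ligand + complex with four exchanged (k = 5.70 /M/min)
    starting complex + incoming ligand → leaving ligand + complex with one exchanged (k = 11.0 /M/min)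
    complex with one exchanged + capture agent → trapped intermediate (k = 0.190 /M/min)
    gas ⇌ incoming ligand, rate k5*(csat - [incoming ligand]) (kL = 0.0610 /min)
    complex with two exchanged + incoming ligand → leaving ligand + complex with three exchanged (k = 1.70 /M/min)

In birch the time to deliver the charge at the fastest entry, the run time multiplied by the charge over C, is 3.31 min, far shorter than the 1.5 h half-life of complex with two exchanged by its step to complex with three exchanged at 0.239 h, and at 1.50 h complex with two exchanged holds 49.5% of the charge. In larch the same time, 248 min, is longer than the 3.0 h allowed, and at 3.00 h incoming ligand stands at 3.10 mM against a saturation of 7.9 mM, with complex with two exchanged at 61.5% and complex with four exchanged at 9.76%.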